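The rate constants are made up; the flask was simulated.

Follow second intermediate through these flasks and ask how much of it meets open intermediate before it decays.

    starting material + reagent → open intermediate (k1 = 25.9 /M/s)
    reagent + partner → second intermediate (k2 = 3.66 /M/s)
    open intermediate + second intermediate → target (k3 = 1.19 /M/s)
    2 open intermediate → homo product (k4 = 0.470 /M/s)
    starting material + protic impurity → quenched substrate (k5 = 14.1 /M/s)
    second intermediate → decomposed reagent (k6 = 0.0112 /s)

all flasks: reagent 12.5 mM; protic impurity 0.500 mM; time 5.0 min

| charge | starting material | partner | remark |
|---|---|---|---|
| grey | 5.0 mM (fed, over 4.0 min) | 7.50 mM | all else is in the flask from the start; the feed brings no volume worth counting |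
| violet | 5.0 mM | 7.50 mM | everything together at the start |
| blue | 5.0 mM | 7.50 mM (fed, over 4.0 min) | all else is in the flask from the start; the feed brings no volume worth counting |
| amber | 5.0 mM | 7.50 mM (in portions, 2, over 4.0 min) | first portion at the start, last at 4.0 min |

- the best flask by amount of target, in percent of the starting material charged; "all alike" if 1.5 percentage points covers them all (grey / violet / blue / amber / all alike)
- amount of target at the end, in percent of the starting material charged, grey
- amount of target at the end, in percent of the starting material charged, violet
- amount of target at the end, in percent of the starting material charged, blue
- amount of target at the end, in percent of the starting material charged, amber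

- in percentages every species weighs as the starting material in it: one homo product counts as two
- for a step with 2 of a species take k times the square, and two of it per event
- run time (grey): 5.0 min

I reckoned violet by hand. Once starting material had become open intermediate, the reagent beyond it, 7.50 mM, matched partner, 7.50 mM, so I allowed that much second intermediate to form. It then had two exits: coupling, at 1.19 /M/s times c(open intermediate), or decay, at 0.0112 /s. By homo coupling on its own, c(open intermediate) has a first half-life of 3.55 min from the full charge, and the coupling to target drains it as well, so I took half the charge, 2.50 mM, as a round value. On that round value I reckoned coupling at 0.00297 /s, slower than decay. I called the coupling rate divided by the sum of both rates the fork, a branching fraction, and it came to 21.0%. Applied to partner's charge, it gave violet 31.5% of target.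

The forecast, made apart from my reckoning, was lower: violet 28% (24% to 32%), blue 23.5%, amber 20.5%, grey 18%. It chose violet, saying “Having everything present at the start gives the largest early overlap”.

The simulation gave violet 29.7%, amber 19.9%, blue 19.6% and grey 17.2%, with violet best.

In violet, the second intermediate spent by the end split between 1.48 mM of target and 4.86 mM of decomposed reagent, so target took 23.4%, against a fork of 21.0%. Grey received starting material over 4.0 min. Within one half-life of second intermediate by decay alone, 1.03 min, the feed delivered 1.29 mM. Taking that as a round value of c(open intermediate), I reckoned the fork for grey at 12.0%, which on partner's charge came to 18.1% of target. Grey held 17.2%.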